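**Retrosynthetic overview** (labdane numbering: ring A = C1–C5 and C10, ring B = C5–C10, side chain C11–C16, C17 on C8, C18/C19 on C4, C20 on C10)

1. Target 26 ⇒ desilylation and 1,3-allylic transposition (C17–OH/Δ7 from a 7-hydroxy-8(17)-ene) ⇒ C15 ester 24 ⇒ diol 17 plus C32 ω-silyloxy acid 23 (two C16 halves).
2. Diol 17 ⇒ 4,4-dimethyl-3-ketone 15 (Wolff–Kishner) ⇒ silyl enol ether 13; the C3 oxygen is present only to bring in the second C4 methyl regiospecifically and is then deleted.
3. 13 ⇒ acyclic tetraene 12 by disconnecting C1–C2 and C5–C10 in one intramolecular [4+2] cycloaddition; rings A and B are formed together in step 9 and no ring is made before or after.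
4. Enabling feature: ring A (C1, C2, C3, C4, C5, C10) is a cyclohexane whose C1–C2 and C5–C10 bonds are exactly the two bonds a C2=C3–C4=C5 diene makes to a C10=C1 dienophile. C10, C1 and the C20 methyl form an isopropenyl group on the C9 stereocentre, and C5 and C10 are also joined through C6–C7–C8–C9, so ring B is the tether of the same cycloaddition.
5. 12 ⇒ (R)-limonene 1: its C4 becomes C9, its isopropenyl group is the dienophile, and the ring-opened arms become C8/C7 and C11–C13/C16.

Key step: step 9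

Remark: C7 is formed in step 7 as a mixture of epimers and carried as such because it becomes sp2 in step 15; the acyl chain is read as 32-hydroxydotriacontanoyl (31 CH2 groups); 16-bromohexadecan-1-ol, 16-bromohexadecanoic acid, (vinyloxy)trimethylsilane and 3-(triphenylphosphoranylidene)butan-2-one are taken as purchasable.

**Route**

Step 1
Reactants: 1 (R)-(+)-limonene
Product: 4 (5R)-7,7-dimethoxy-5-(prop-1-en-2-yl)heptan-2-one, via hydroperoxy aldehyde 2 (not isolated), via hydroperoxy acetal 3 (not isolated)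
Conditions: O3 (1 equiv), CH2Cl2/MeOH, −78 °C; TsOH·H2O (cat.), rt; NaHCO3, then Me2S, rt
Reagents that add atoms: ozone O=[O+][O-]; methanol CO
Why: Ozonolysis with terminal differentiation: ozone should attack the trisubstituted ring alkene much faster than the 1,1-disubstituted isopropenyl group, acid in methanol turns the aldehyde end into its dimethyl acetal and Me2S reduces the methoxy hydroperoxide to the methyl ketone, while the stereocentre (future C9) is not touched.

Step 2
Reactants: 4 (5R)-7,7-dimethoxy-5-(prop-1-en-2-yl)heptan-2-one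
Product: 5 ethyl (2E,6R)-8,8-dimethoxy-3-methyl-6-(prop-1-en-2-yl)oct-2-enoate
Conditions: (EtO)2P(O)CH2CO2Et, NaH, THF, 0 → 50 °C
Reagents that add atoms: triethyl phosphonoacetate CCOC(=O)CP(=O)(OCC)OCC
Why: Horner–Wadsworth–Emmons olefination of the methyl ketone should give mainly the E enoate (chain trans to the ester), and the minor Z isomer is to be removed by chromatography here or after step 3.

Step 3
Reactants: 5 ethyl (2E,6R)-8,8-dimethoxy-3-methyl-6-(prop-1-en-2-yl)oct-2-enoate
Product: 6 (2E,6R)-8,8-dimethoxy-3-methyl-6-(prop-1-en-2-yl)oct-2-en-1-ol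
Conditions: i-Bu2AlH, CH2Cl2, −78 °C; aq. potassium sodium tartrate
Reagents that add atoms: none
Why: 1,2-Reduction of a conjugated ester by an aluminium hydride at low temperature gives the allylic alcohol and should leave the acetal and both alkenes untouched.

Step 4
Reactants: 6 (2E,6R)-8,8-dimethoxy-3-methyl-6-(prop-1-en-2-yl)oct-2-en-1-ol
Product: 7 tert-butyl{[(2E,6R)-8,8-dimethoxy-3-methyl-6-(prop-1-en-2-yl)oct-2-en-1-yl]oxy}dimethylsilane
Conditions: TBSCl, imidazole, CH2Cl2, 0 °C → rt
Reagents that add atoms: tert-butyldimethylsilyl chloride CC(C)(C)[Si](C)(C)Cl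
Why: Standard silyl ether protection of the primary allylic alcohol (C15–O), which must survive the base and organolithium steps that follow.

Step 5
Reactants: 7 tert-butyl{[(2E,6R)-8,8-dimethoxy-3-methyl-6-(prop-1-en-2-yl)oct-2-en-1-yl]oxy}dimethylsilane
Product: 8 (3R,6E)-8-[(tert-butyldimethylsilyl)oxy]-6-methyl-3-(prop-1-en-2-yl)oct-6-enal
Conditions: LiBF4, MeCN/H2O (50:1), rt
Reagents that add atoms: water O
Why: Mild Lewis-acid-mediated acetal hydrolysis of an acyclic dimethyl acetal, which a primary tert-butyldimethylsilyl ether should survive.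

Step 6
Reactants: 8 (3R,6E)-8-[(tert-butyldimethylsilyl)oxy]-6-methyl-3-(prop-1-en-2-yl)oct-6-enal
Product: 9 (3S,6E)-8-[(tert-butyldimethylsilyl)oxy]-6-methyl-2-methylidene-3-(prop-1-en-2-yl)oct-6-enal
Conditions: aq. CH2O (37%), pyrrolidine (10 mol%), EtCO2H (10 mol%), i-PrOH, 45 °C
Reagents that add atoms: formaldehyde C=O
Why: Amine-catalysed Mannich condensation and elimination (organocatalytic α-methylenation of an aldehyde) installs C17 as a methylene group; the neighbouring stereocentre carries no acidified hydrogen and should not epimerise (its descriptor changes only by priority).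

Step 7
Reactants: 9 (3S,6E)-8-[(tert-butyldimethylsilyl)oxy]-6-methyl-2-methylidene-3-(prop-1-en-2-yl)oct-6-enal
Product: 11 (3E,8S,11E)-13-[(tert-butyldimethylsilyl)oxy]-6-hydroxy-3,11-dimethyl-7-methylidene-8-(prop-1-en-2-yl)trideca-3,11-dien-2-one (both carbinol epimers), via β-hydroxy aldehyde 10 (not isolated)
Conditions: CH2=CHOSiMe3, BF3·OEt2, CH2Cl2, −78 °C; aq. NaHCO3; crude aldehyde, Ph3P=C(Me)C(O)Me, CH2Cl2, rt
Reagents that add atoms: (vinyloxy)trimethylsilane C=CO[Si](C)(C)C; 3-(triphenylphosphoranylidene)butan-2-one CC(=O)C(C)=P(c1ccccc1)(c1ccccc1)c1ccccc1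
Why: Mukaiyama aldol addition of the acetaldehyde enol silane to the BF3-activated aldehyde (1,2-addition, C7 carbinol without control) followed by Wittig olefination of the crude aldol with a stabilised ylide, which should give the E-configured α-methyl enone.

Step 8
Reactants: 11 (3E,8S,11E)-13-[(tert-butyldimethylsilyl)oxy]-6-hydroxy-3,11-dimethyl-7-methylidene-8-(prop-1-en-2-yl)trideca-3,11-dien-2-one
Product: 12 tert-butyl{[(2E,6S,10E)-3,11-dimethyl-7-methylidene-6-(prop-1-en-2-yl)-8,12-bis(triethylsilyloxy)trideca-2,10,12-trien-1-yl]oxy}dimethylsilane (both C8 epimers)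
Conditions: Et3SiOTf, Et3N, CH2Cl2, −78 → 0 °C
Reagents that add atoms: triethylsilyl trifluoromethanesulfonate CC[Si](CC)(CC)OS(=O)(=O)C(F)(F)F
Why: Soft enolisation of the methyl enone (silyl triflate and amine) deprotonates the methyl group and gives the cross-conjugated 2-silyloxy-1,3-diene, and the secondary alcohol is silylated in the same operation.

Step 9
Reactants: 12 tert-butyl{[(2E,6S,10E)-3,11-dimethyl-7-methylidene-6-(prop-1-en-2-yl)-8,12-bis(triethylsilyloxy)trideca-2,10,12-trien-1-yl]oxy}dimethylsilane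
Product: 13 ent-15-(tert-butyldimethylsilyloxy)-3,7ξ-bis(triethylsilyloxy)-18-norlabda-3,8(17),13E-triene (trans-fused octalin; 5-H and 9-H on the face opposite to the C10 methyl)
Conditions: toluene (0.01 M), BHT, 190 °C, sealed tube
Reagents that add atoms: none
Why: Thermal intramolecular Diels–Alder reaction of a 1,7,9-decatriene: the 2-silyloxy-3-methyl diene C2=C3–C4=C5 (biased towards s-cis by its 2,3-disubstitution) adds suprafacially across the isopropenyl double bond C10=C1 in one concerted [4+2] event that makes C1–C2 and C5–C10. The closest known reaction type is the thermal cyclisation of unactivated 2-methyl-1,7,9-decatrienes and of silyloxy-diene trienes to angularly methylated octalins. Ring A is closed as the new cyclohexene of the cycloaddition, and ring B is closed in the same event as the six-membered ring that the four-atom tether C6–C7–C8–C9 spans between the diene terminus C5 and the substituted dienophile carbon C10 (fused bicyclisation through a chair-like tether). The new stereocentres C5 and C10 are controlled by the limonene-derived centre C9 and by the (E)-C4=C5 geometry: with the C9 side chain pseudo-equatorial and anti to the forming C5–C10 bond, the tether exo and the C20 methyl endo, the trans-fused octalin with H-5 and H-9 on the face opposite to the C10 methyl should result. The step needs trans over cis ring fusion and one diene face; the C9 stereocentre, the E diene and the C4 methyl next to the tether (which clashes with the tether in the folded arrangement leading to cis fusion) are what should secure it, whereas the C7 silyloxy group is a spectator that takes the position its configuration dictates. The enol silyl ether left at C3–C4 is the handle for the second C4 methyl in step 10.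

Step 10
Reactants: 13 ent-15-(tert-butyldimethylsilyloxy)-3,7ξ-bis(triethylsilyloxy)-18-norlabda-3,8(17),13E-triene
Product: 15 ent-15-(tert-butyldimethylsilyloxy)-7ξ-(triethylsilyloxy)labda-8(17),13E-dien-3-one, via lithium enolate 14 (not isolated)
Conditions: MeLi, THF, 0 °C → rt; then MeI, DMPU, −78 → 0 °C
Reagents that add atoms: iodomethane CI
Why: Regiospecific enolate generation from a silyl enol ether (MeLi attacks silicon) followed by C-methylation of the tetrasubstituted enolate at C4; no stereocentre is created because C4 becomes the gem-dimethyl carbon.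

Step 11
Reactants: 15 ent-15-(tert-butyldimethylsilyloxy)-7ξ-(triethylsilyloxy)labda-8(17),13E-dien-3-one
Product: 17 ent-labda-8(17),13E-diene-7ξ,15-diol, via hydrazone 16 (not isolated)
Conditions: N2H4·H2O, (HOCH2CH2)2O, 130 °C; then KOH, 200 °C
Reagents that add atoms: none
Why: Wolff–Kishner reduction (Huang–Minlon procedure), established for hindered 4,4-dimethyl-3-ketones, removes the C3 carbonyl, and the hot KOH/glycol medium should also cleave both silyl ethers; isolated alkenes and the stereocentres are not affected.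

Step 12
Reactants: 18 16-bromohexadecan-1-ol
Product: 19 [(16-bromohexadecyl)oxy](tert-butyl)dimethylsilane
Conditions: TBSCl, imidazole, DMF, rt
Reagents that add atoms: tert-butyldimethylsilyl chloride CC(C)(C)[Si](C)(C)Cl
Why: Standard silyl protection so that the bromide can be converted into a Grignard reagent.

Step 13
Reactants: 19 [(16-bromohexadecyl)oxy](tert-butyl)dimethylsilane; 20 16-bromohexadecanoic acid
Product: 23 32-[(tert-butyldimethylsilyl)oxy]dotriacontanoic acid, via Grignard reagent 21 (not isolated), via magnesium carboxylate 22 (not isolated)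
Conditions: 19, Mg, THF, 45 °C; 20, MeMgCl (1 equiv), THF, −20 °C; combine, Li2CuCl4 (3 mol%), −20 → 0 °C; aq. NH4Cl
Reagents that add atoms: none
Why: Copper-catalysed sp3–sp3 cross-coupling of a primary alkyl Grignard reagent with a primary alkyl bromide, with the acid masked in the flask as its magnesium carboxylate, joins the two C16 halves.

Step 14
Reactants: 17 ent-labda-8(17),13E-diene-7ξ,15-diol; 23 32-[(tert-butyldimethylsilyl)oxy]dotriacontanoic acid
Product: 24 ent-7ξ-hydroxylabda-8(17),13E-dien-15-yl 32-[(tert-butyldimethylsilyl)oxy]dotriacontanoate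
Conditions: EDC·HCl, DMAP (cat.), CH2Cl2, 0 °C → rt
Reagents that add atoms: none
Why: Carbodiimide (Steglich) esterification with one equivalent of acid should acylate the unhindered primary allylic C15 hydroxyl in preference to the hindered secondary ring hydroxyl at C7.

Step 15
Reactants: 24 ent-7ξ-hydroxylabda-8(17),13E-dien-15-yl 32-[(tert-butyldimethylsilyl)oxy]dotriacontanoate
Product: 25 ent-17-hydroxylabda-7,13E-dien-15-yl 32-[(tert-butyldimethylsilyl)oxy]dotriacontanoate
Conditions: Ph3SiOReO3 (5 mol%), Et2O, 0 °C → rt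
Reagents that add atoms: none
Why: Rhenium-oxo-catalysed 1,3-transposition of an allylic alcohol through the [3,3] shift of its perrhenate ester; the equilibrium should favour the primary alcohol with the trisubstituted C7=C8 ring alkene over the secondary alcohol with the exocyclic methylene, both C7 epimers converge, and the alkene geometry is fixed by ring B.

Step 16
Reactants: 25 ent-17-hydroxylabda-7,13E-dien-15-yl 32-[(tert-butyldimethylsilyl)oxy]dotriacontanoate
Product: 26 ent-17-hydroxylabda-7,13E-dien-15-yl 32-hydroxydotriacontanoate (target CNP0264179.1)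
Conditions: HF·pyridine, pyridine/THF, 0 °C → rt
Reagents that add atoms: none
Why: Buffered fluoride cleavage of the primary silyl ether, which should leave the allylic ester, the allylic alcohol and both alkenes intact.

**Compound list**

1 | (R)-(+)-limonene, (4R)-1-methyl-4-(prop-1-en-2-yl)cyclohex-1-ene | CC1=CC[C@@H](CC1)C(C)=C | starting material
2 | (3R)-6-hydroperoxy-6-methoxy-3-(prop-1-en-2-yl)heptanal (C6 epimers) | CC(OC)(OO)CC[C@@H](C(C)=C)CC=O | intermediate (not isolated)
3 | (5R)-2-hydroperoxy-2,7,7-trimethoxy-5-(prop-1-en-2-yl)heptane (C2 epimers) | CC(OC)(OO)CC[C@@H](C(C)=C)CC(OC)OC | intermediate (not isolated)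
4 | (5R)-7,7-dimethoxy-5-(prop-1-en-2-yl)heptan-2-one | CC(=O)CC[C@@H](C(C)=C)CC(OC)OC | intermediate
5 | ethyl (2E,6R)-8,8-dimethoxy-3-methyl-6-(prop-1-en-2-yl)oct-2-enoate | CCOC(=O)/C=C(\C)CC[C@@H](C(C)=C)CC(OC)OC | intermediate
6 | (2E,6R)-8,8-dimethoxy-3-methyl-6-(prop-1-en-2-yl)oct-2-en-1-ol | OC/C=C(\C)CC[C@@H](C(C)=C)CC(OC)OC | intermediate
7 | tert-butyl{[(2E,6R)-8,8-dimethoxy-3-methyl-6-(prop-1-en-2-yl)oct-2-en-1-yl]oxy}dimethylsilane | CC(C)(C)[Si](C)(C)OC/C=C(\C)CC[C@@H](C(C)=C)CC(OC)OC | intermediate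
8 | (3R,6E)-8-[(tert-butyldimethylsilyl)oxy]-6-methyl-3-(prop-1-en-2-yl)oct-6-enal | CC(C)(C)[Si](C)(C)OC/C=C(\C)CC[C@@H](C(C)=C)CC=O | intermediate
9 | (3S,6E)-8-[(tert-butyldimethylsilyl)oxy]-6-methyl-2-methylidene-3-(prop-1-en-2-yl)oct-6-enal | CC(C)(C)[Si](C)(C)OC/C=C(\C)CC[C@@H](C(C)=C)C(=C)C=O | intermediate
10 | (5S,8E)-10-[(tert-butyldimethylsilyl)oxy]-3-hydroxy-8-methyl-4-methylidene-5-(prop-1-en-2-yl)dec-8-enal (C3 epimers) | CC(C)(C)[Si](C)(C)OC/C=C(\C)CC[C@@H](C(C)=C)C(=C)C(O)CC=O | intermediate (not isolated)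
11 | (3E,8S,11E)-13-[(tert-butyldimethylsilyl)oxy]-6-hydroxy-3,11-dimethyl-7-methylidene-8-(prop-1-en-2-yl)trideca-3,11-dien-2-one (C6 epimers) | CC(C)(C)[Si](C)(C)OC/C=C(\C)CC[C@@H](C(C)=C)C(=C)C(O)C/C=C(\C)C(C)=O | intermediate
12 | tert-butyl{[(2E,6S,10E)-3,11-dimethyl-7-methylidene-6-(prop-1-en-2-yl)-8,12-bis(triethylsilyloxy)trideca-2,10,12-trien-1-yl]oxy}dimethylsilane (C8 epimers) | CC(C)(C)[Si](C)(C)OC/C=C(\C)CC[C@@H](C(C)=C)C(=C)C(O[Si](CC)(CC)CC)C/C=C(\C)C(=C)O[Si](CC)(CC)CC | intermediate
13 | ent-15-(tert-butyldimethylsilyloxy)-3,7ξ-bis(triethylsilyloxy)-18-norlabda-3,8(17),13E-triene (trans-fused; 5-H and 9-H opposite to the C10 methyl) | CC(C)(C)[Si](C)(C)OC/C=C(\C)CC[C@@H]1C(=C)C(O[Si](CC)(CC)CC)C[C@@H]2C(C)=C(O[Si](CC)(CC)CC)CC[C@@]12C | intermediate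
14 | lithium C3 enolate of 15 (lacking the second C4 methyl) | [Li+].CC(C)(C)[Si](C)(C)OC/C=C(\C)CC[C@@H]1C(=C)C(O[Si](CC)(CC)CC)C[C@@H]2C(C)=C([O-])CC[C@@]12C | intermediate (not isolated)
15 | ent-15-(tert-butyldimethylsilyloxy)-7ξ-(triethylsilyloxy)labda-8(17),13E-dien-3-one | CC(C)(C)[Si](C)(C)OC/C=C(\C)CC[C@@H]1C(=C)C(O[Si](CC)(CC)CC)C[C@@H]2C(C)(C)C(=O)CC[C@@]12C | intermediate
16 | hydrazone of 15 | CC(C)(C)[Si](C)(C)OC/C=C(\C)CC[C@@H]1C(=C)C(O[Si](CC)(CC)CC)C[C@@H]2C(C)(C)C(=NN)CC[C@@]12C | intermediate (not isolated)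
17 | ent-labda-8(17),13E-diene-7ξ,15-diol, (2E)-5-[(1S,4aR,8aR)-3-hydroxy-5,5,8a-trimethyl-2-methylidenedecahydronaphthalen-1-yl]-3-methylpent-2-en-1-ol (C3 epimers) | OC/C=C(\C)CC[C@@H]1C(=C)C(O)C[C@@H]2C(C)(C)CCC[C@@]12C | intermediate
18 | 16-bromohexadecan-1-ol | OCCCCCCCCCCCCCCCCBr | starting material
19 | [(16-bromohexadecyl)oxy](tert-butyl)dimethylsilane | CC(C)(C)[Si](C)(C)OCCCCCCCCCCCCCCCCBr | intermediate
20 | 16-bromohexadecanoic acid | OC(=O)CCCCCCCCCCCCCCCBr | starting material
21 | {16-[(tert-butyldimethylsilyl)oxy]hexadecyl}magnesium bromide | CC(C)(C)[Si](C)(C)OCCCCCCCCCCCCCCCC[Mg]Br | intermediate (not isolated)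
22 | chloromagnesium 16-bromohexadecanoate | BrCCCCCCCCCCCCCCCC(=O)O[Mg]Cl | intermediate (not isolated)
23 | 32-[(tert-butyldimethylsilyl)oxy]dotriacontanoic acid | CC(C)(C)[Si](C)(C)OCCCCCCCCCCCCCCCCCCCCCCCCCCCCCCCC(=O)O | intermediate
24 | ent-7ξ-hydroxylabda-8(17),13E-dien-15-yl 32-[(tert-butyldimethylsilyl)oxy]dotriacontanoate | CC(C)(C)[Si](C)(C)OCCCCCCCCCCCCCCCCCCCCCCCCCCCCCCCC(=O)OC/C=C(\C)CC[C@@H]1C(=C)C(O)C[C@@H]2C(C)(C)CCC[C@@]12C | intermediate
25 | ent-17-hydroxylabda-7,13E-dien-15-yl 32-[(tert-butyldimethylsilyl)oxy]dotriacontanoate | CC(C)(C)[Si](C)(C)OCCCCCCCCCCCCCCCCCCCCCCCCCCCCCCCC(=O)OC/C=C(\C)CC[C@@H]1C(CO)=CC[C@@H]2C(C)(C)CCC[C@@]12C | intermediate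
26 | (2E)-5-[(1S,4aR,8aR)-2-(hydroxymethyl)-5,5,8a-trimethyl-1,4,4a,5,6,7,8,8a-octahydronaphthalen-1-yl]-3-methylpent-2-en-1-yl 32-hydroxydotriacontanoate | C/C(=C\COC(=O)CCCCCCCCCCCCCCCCCCCCCCCCCCCCCCCO)CC[C@@H]1C(CO)=CC[C@@H]2C(C)(C)CCC[C@@]12C | target

**Step count and risks**

Total step count: 16. Longest linear sequence: 14 steps (steps 1–11 and 14–16 from (R)-limonene); the C32 acid branch is steps 12 and 13.

Steps most likely to fail:

1. Step 9 (cycloaddition). The unactivated isopropenyl group may react too slowly at temperatures the silyl dienol ether tolerates, so that a [3,3] shift of the 3-silyloxy-1,5-diene unit (C17=C8–C7–C6–C5=C4) or decomposition competes. Control of ring fusion and of the diene face may also erode, the more so because two C7 epimers are cyclised. The fallback activates the dienophile at a higher oxidation level; it sets out from 11 and comes back at 17. The C7 hydroxyl of 11 is silylated (TBSOTf, 2,6-lutidine) to the C7 tert-butyldimethylsilyl ether F1. Allylic oxidation of the isopropenyl methyl group (SeO2 cat., t-BuOOH, CH2Cl2) should give the 2-substituted allyl alcohol F2, relying on the lower reactivity of the two alkenes that carry allylic silyloxy groups, and MnO2 then gives the 2-substituted acrolein F3. Et3SiOTf/Et3N gives the silyl dienol ether F4, in which an electron-rich diene faces an enal. The cycloaddition should then run in toluene at 40–60 °C (or with Me2AlCl at −78 °C) with the formyl group endo, giving the trans-fused cycloadduct with an angular formyl group F5. Fluoride-induced methylation (BnMe3NF, MeI, THF; MeLi is avoided because of the aldehyde) gives the keto aldehyde F6. The Wolff–Kishner conditions of step 11 then reduce both carbonyl groups through the bis-hydrazone F7 (C3=O to CH2, the formyl group to the C20 methyl) and cleave the silyl ethers, which returns the route to 17.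

2. Step 7 (acetaldehyde aldol and olefination). The β-hydroxy aldehyde may react again with the enol silane (oligo-aldol), lose water, or the enol silane may add in a conjugate sense to the 2-substituted acrolein. The fallback uses an ester-level two-carbon donor; it sets out from 9 and comes back at 12. Reformatsky addition (Zn, BrCH2CO2Et, THF) gives the β-hydroxy ester F8. Et3SiCl/imidazole gives its triethylsilyl ether F9. i-Bu2AlH at −78 °C gives the β-silyloxy aldehyde F10. The Wittig reagent of step 7 gives the silyl-protected enone F11. Et3SiOTf/Et3N then forms the dienol ether, which is 12.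

3. Step 15 (allylic transposition). The perrhenate-mediated shift is an equilibrium through allyl-cation-like species, so incomplete conversion, elimination to a 6,8(17)-diene or ionisation of the C15 allylic ester may occur. The fallback is an irreversible ester rearrangement; it sets out from 24 and comes back at 25. Chloroacetylation ((ClCH2CO)2O, pyridine) gives the C7 chloroacetate F12. A [3,3] rearrangement of the allylic ester catalysed by PdCl2(MeCN)2 (divalent palladium, THF, rt) should give the C17 chloroacetate with the C7=C8 alkene F13. Thiourea/NaHCO3 in EtOH removes the chloroacetyl group in the presence of the long-chain ester and gives 25.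

**Further compounds**

F1 | step 9 | C7 tert-butyldimethylsilyl ether of 11 | CC(C)(C)[Si](C)(C)OC/C=C(\C)CC[C@@H](C(C)=C)C(=C)C(O[Si](C)(C)C(C)(C)C)C/C=C(\C)C(C)=O
F2 | step 9 | 2-substituted allyl alcohol (C20 hydroxylated F1) | CC(C)(C)[Si](C)(C)OC/C=C(\C)CC[C@@H](C(=C)CO)C(=C)C(O[Si](C)(C)C(C)(C)C)C/C=C(\C)C(C)=O
F3 | step 9 | 2-substituted acrolein (C20 aldehyde) | CC(C)(C)[Si](C)(C)OC/C=C(\C)CC[C@@H](C(=C)C=O)C(=C)C(O[Si](C)(C)C(C)(C)C)C/C=C(\C)C(C)=O
F4 | step 9 | triethylsilyl dienol ether of F3 | CC(C)(C)[Si](C)(C)OC/C=C(\C)CC[C@@H](C(=C)C=O)C(=C)C(O[Si](C)(C)C(C)(C)C)C/C=C(\C)C(=C)O[Si](CC)(CC)CC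
F5 | step 9 | trans-fused cycloadduct with angular formyl group at C10 | CC(C)(C)[Si](C)(C)OC/C=C(\C)CC[C@@H]1C(=C)C(O[Si](C)(C)C(C)(C)C)C[C@@H]2C(C)=C(O[Si](CC)(CC)CC)CC[C@@]12C=O
F6 | step 9 | 4,4-dimethyl-3-keto C20 aldehyde | CC(C)(C)[Si](C)(C)OC/C=C(\C)CC[C@@H]1C(=C)C(O[Si](C)(C)C(C)(C)C)C[C@@H]2C(C)(C)C(=O)CC[C@@]12C=O
F7 | step 9 | bis-hydrazone of F6 | CC(C)(C)[Si](C)(C)OC/C=C(\C)CC[C@@H]1C(=C)C(O[Si](C)(C)C(C)(C)C)C[C@@H]2C(C)(C)C(=NN)CC[C@@]12C=NN
F8 | step 7 | ethyl (5S,8E)-10-[(tert-butyldimethylsilyl)oxy]-3-hydroxy-8-methyl-4-methylidene-5-(prop-1-en-2-yl)dec-8-enoate (C3 epimers) | CC(C)(C)[Si](C)(C)OC/C=C(\C)CC[C@@H](C(C)=C)C(=C)C(O)CC(=O)OCC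
F9 | step 7 | triethylsilyl ether of F8 | CC(C)(C)[Si](C)(C)OC/C=C(\C)CC[C@@H](C(C)=C)C(=C)C(O[Si](CC)(CC)CC)CC(=O)OCC
F10 | step 7 | β-(triethylsilyloxy) aldehyde | CC(C)(C)[Si](C)(C)OC/C=C(\C)CC[C@@H](C(C)=C)C(=C)C(O[Si](CC)(CC)CC)CC=O
F11 | step 7 | C7 triethylsilyl ether of 11 | CC(C)(C)[Si](C)(C)OC/C=C(\C)CC[C@@H](C(C)=C)C(=C)C(O[Si](CC)(CC)CC)C/C=C(\C)C(C)=O
F12 | step 15 | C7 chloroacetate of 24 | CC(C)(C)[Si](C)(C)OCCCCCCCCCCCCCCCCCCCCCCCCCCCCCCCC(=O)OC/C=C(\C)CC[C@@H]1C(=C)C(OC(=O)CCl)C[C@@H]2C(C)(C)CCC[C@@]12C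
F13 | step 15 | C17 chloroacetate with C7=C8 alkene | CC(C)(C)[Si](C)(C)OCCCCCCCCCCCCCCCCCCCCCCCCCCCCCCCC(=O)OC/C=C(\C)CC[C@@H]1C(COC(=O)CCl)=CC[C@@H]2C(C)(C)CCC[C@@]12C
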